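**Plan**

1. Numbering: decalin carbons C1–C10 (C3 ketone, C4 gem-dimethyl, C5 ring-fusion CH, C6 and C7 the two CH2 of ring B, C8 carbinol, C9 carries the chain from C11, C10 carries the angular methyl); C30 is the CH2OAc carbon.
2. Retrosynthesis cuts, in order: the acetate and the C30–O bond (late allylic oxidation); one C4–CH3 bond; both ring B bonds to the C6–C7 unit (C5–C6 and C7–C8) in one step; the C4=C5 bond of ring A (aldol); then C10–C1 and C9–C11 on a butenolide.
3. Enabling feature: C8 (carbonyl carbon of an acetyl group on C9) and C5 (β-carbon of the C3 enone of ring A) are both electrophilic and sit exactly two carbons apart across ring B. An ethene unit of reversed polarity (a zirconacyclopropane, i.e. an ethane-1,2-diyl dianion) can bridge them, and the enolate left at C3/C4 then takes the second C4 methyl.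
4. Forward order: chain plus (S)-butenolide gives a lactone carrying C8, C9 and C10; ring A is closed; ring B is closed onto ring A; C4 is methylated; C30 is oxidised and acetylated.
5. Stereochemistry: C9 from the stereocentre of (S)-γ-valerolactone (trans conjugate addition; that centre later becomes the C8 carbonyl); C10 by alkylation of the lactone enolate anti to the C9 chain; C8 by Felkin–Anh addition controlled by C9; C5 by tether delivery (cis ring fusion).

Key step: step 11

Remark: as written, the SMILES has H-5 and the C10 methyl on the same face (rings A and B cis-fused), the C9 chain and the C8 methyl on that face too, and the C8 hydroxyl on the other; the route is designed for exactly this isomer (5S,8R,9R,10S).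

**Route**

Step 1
Reactants: 1 (S)-γ-valerolactone
Product: 3 (5S)-5-methylfuran-2(5H)-one, via α-phenylselanyl lactone 2 (not isolated)
Conditions: LiN(iPr)2, THF, −78 °C; PhSeBr, −78 °C; then AcOH, H2O2 (30 %), 0 °C → rt
Reagents that add atoms: none
Why: Selenenylation of the lactone enolate followed by oxidation and syn elimination of the selenoxide should introduce the 3,4-double bond without touching the C5 stereocentre, which stays S (selenoxide elimination).

Step 2
Reactants: 4 (2E,6E)-farnesyl bromide
Product: 5 isopropoxydimethyl[(3E,7E)-4,8,12-trimethyltrideca-3,7,11-trien-1-yl]silane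
Conditions: (iPrO)Me2SiCH2MgCl (from (iPrO)Me2SiCH2Cl and Mg, THF), CuBr·SMe2 (5 mol %), THF, −20 → 0 °C
Reagents that add atoms: (isopropoxydimethylsilyl)methylmagnesium chloride CC(C)O[Si](C)(C)C[Mg]Cl
Why: Copper-catalysed coupling of the primary allylic bromide with the silylmethyl Grignard reagent, a hydroxymethyl anion equivalent, should take place at the unsubstituted allylic terminus with the E,E geometry kept (allylic substitution of the Kumada type).

Step 3
Reactants: 5 isopropoxydimethyl(homofarnesyl)silane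
Product: 6 (3E,7E)-homofarnesol [(3E,7E)-4,8,12-trimethyltrideca-3,7,11-trien-1-ol]
Conditions: H2O2 (30 %), KF, KHCO3, THF/MeOH, rt
Reagents that add atoms: hydrogen peroxide OO
Why: Tamao–Fleming oxidation should replace the C–Si bond by C–OH under conditions that leave the three trisubstituted alkenes alone.

Step 4
Reactants: 6 (3E,7E)-homofarnesol
Product: 7 (3E,7E)-homofarnesyl bromide [(3E,7E)-1-bromo-4,8,12-trimethyltrideca-3,7,11-triene]
Conditions: CBr4, PPh3, CH2Cl2, 0 °C
Reagents that add atoms: tetrabromomethane BrC(Br)(Br)Br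
Why: Appel bromination should convert the primary homoallylic alcohol into the bromide without allylic transposition, because the hydroxyl is one carbon removed from the alkene.

Step 5
Reactants: 8 ethyl vinyl ketone (pent-1-en-3-one)
Product: 10 2-(2-bromoethyl)-2-ethyl-1,3-dioxolane, via 1-bromopentan-3-one 9 (not isolated)
Conditions: HBr (anhydrous), CH2Cl2, 0 °C; then ethane-1,2-diol, rt
Reagents that add atoms: hydrogen bromide Br; ethane-1,2-diol OCCO
Why: Conjugate addition of HBr to the enone and acid-catalysed ketalisation of the β-bromo ketone should give the protected 3-oxopentyl electrophile (hydrobromination then acetal formation).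

Step 6
Reactants: 7 (3E,7E)-homofarnesyl bromide; 3 (5S)-5-methylfuran-2(5H)-one
Product: 13 (3R,4R,5S)-3,5-dimethyl-4-[(3E,7E)-4,8,12-trimethyltrideca-3,7,11-trien-1-yl]oxolan-2-one, via homofarnesylmagnesium bromide 11 (not isolated), via bromomagnesium lactone enolate 12 (not isolated)
Conditions: Mg, THF, rt; then CuBr·SMe2 (10 mol %), 3, THF, −40 °C; then MeI, DMPU, −40 → 0 °C
Reagents that add atoms: iodomethane CI
Why: Copper-catalysed conjugate addition of the Grignard reagent to the butenolide should occur anti to the C5 methyl group, which fixes the chain-bearing carbon (C9 of the target) as R, and the enolate should be methylated anti to the new chain (tandem conjugate addition and enolate alkylation).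

Step 7
Reactants: 13 the 3,5-dimethyl-4-homofarnesyl lactone; 10 2-(2-bromoethyl)-2-ethyl-1,3-dioxolane
Product: 15 (3R,4R,5S)-3-[2-(2-ethyl-1,3-dioxolan-2-yl)ethyl]-3,5-dimethyl-4-[(3E,7E)-4,8,12-trimethyltrideca-3,7,11-trien-1-yl]oxolan-2-one, via lithium lactone enolate 14 (not isolated)
Conditions: LiN(iPr)2, THF, −78 °C; then 10, DMPU, Bu4NI (10 mol %), −78 → 0 °C
Reagents that add atoms: none
Why: Alkylation of the lactone enolate should occur on the face opposite the adjacent chain, so the new arm (C1–C2) ends trans and the methyl group cis to the chain, which is the C10 configuration of the target (diastereoselective enolate alkylation forming a quaternary centre).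

Step 8
Reactants: 15 the quaternary lactone
Product: 16 (2R,3R,4S)-2-[2-(2-ethyl-1,3-dioxolan-2-yl)ethyl]-2-methyl-3-[(3E,7E)-4,8,12-trimethyltrideca-3,7,11-trien-1-yl]pentane-1,4-diol
Conditions: LiAlH4, THF, 0 °C
Reagents that add atoms: none
Why: LiAlH4 should reduce the lactone to the 1,4-diol and leave the ketal and the alkenes untouched (hydride reduction).

Step 9
Reactants: 16 the 1,4-diol
Product: 17 (2R,3R,6E,10E)-3-acetyl-2-[2-(2-ethyl-1,3-dioxolan-2-yl)ethyl]-2,7,11,15-tetramethylhexadeca-6,10,14-trienal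
Conditions: (COCl)2, DMSO, CH2Cl2, −78 °C; Et3N, −78 → −20 °C
Reagents that add atoms: none
Why: Swern oxidation activates both hydroxyls before either carbonyl is released, so the diol should go to the keto aldehyde without closing to a lactol and back to the lactone, and the hindered C9 centre next to the new ketone should stay unenolised at low temperature.

Step 10
Reactants: 17 the keto aldehyde ketal
Product: 19 (4S)-2,4-dimethyl-4-[(3R,6E,10E)-7,11,15-trimethyl-2-oxohexadeca-6,10,14-trien-3-yl]cyclohex-2-en-1-one, via diketo aldehyde 18 (not isolated)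
Conditions: PPTS, acetone/H2O, 40 °C; then pyrrolidine (0.5 equiv), AcOH (0.5 equiv), MeOH, 40 °C
Reagents that add atoms: none
Why: Mild acid should free the ethyl ketone and the amine salt should then condense its C4 methylene with the non-enolisable C5 aldehyde in a six-membered aldol condensation to the conjugated ring A enone, the closures from the acetyl methyl group being five-membered enolendo processes and C9 being too hindered to enolise under these conditions (intramolecular aldol condensation).

Step 11
Reactants: 19 the ring A enone with the acetyl group on C9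
Product: 21 (1R,2R,4aS,8aS)-2,5,8a-trimethyl-1-[(3E,7E)-4,8,12-trimethyltrideca-3,7,11-trien-1-yl]-6-(trimethylsilyloxy)-1,2,3,4,4a,7,8,8a-octahydronaphthalen-2-ol, via 2-oxazirconacyclopentane 20 (not isolated)
Conditions: Cp2ZrCl2 (1.2 equiv), EtMgBr (2.4 equiv), THF, −78 °C, 1 h; 19, −78 → 0 °C; then CuBr·SMe2 (15 mol %), Me3SiCl, 0 °C → rt; aq. NaHCO3
Reagents that add atoms: (η2-ethene)zirconocene Cp2Zr(C2H4), made in the flask from Cp2ZrCl2 and EtMgBr, C1C[Zr]1(C2C=CC=C2)C3C=CC=C3; chlorotrimethylsilane C[Si](C)(C)Cl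
Why: Proposed new method: Cp2Zr(C2H4), a formally divalent zirconium–ethene complex that behaves as an ethane-1,2-diyl dianion, should couple with the C8 methyl ketone to the oxazirconacycle 20 (C7–C8 bond), and after Zr-to-Cu transmetalation the remaining Zr–C6 bond should add in a 1,4 sense to C5 of the ring A enone (C5–C6 bond), the enolate being held as its trimethylsilyl ether; the closest known reaction types are the coupling of zirconocene–alkene complexes with ketones to oxazirconacycles and the copper-mediated conjugate addition of alkylzirconocenes and zirconacycles to enones, here merged and made intramolecular. Ring B closes in the second event in a 6-exo-trig mode. C8 is set in the first event by the adjacent C9 stereocentre in the Felkin–Anh sense (C7 enters anti to the quaternary C10 and past H-9), which puts the hydroxyl trans to the chain; C5 is set in the second event by the tether, because C6 can only reach the enone face that carries C9, which gives the cis ring fusion with H-5 and the C10 methyl on the same side. The step needs coupling at the saturated ketone and not at the enone carbonyl: the fixed s-trans enone cannot bind zirconium as a chelated oxadiene and its conjugated carbonyl is the less electrophilic one, and using exactly two equivalents of EtMgBr per zirconium leaves no free Grignard reagent to enolise C9.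

Step 12
Reactants: 21 the silyl enol ether
Product: 23 (4aS,5R,6R,8aS)-6-hydroxy-1,1,4a,6-tetramethyl-5-[(3E,7E)-4,8,12-trimethyltrideca-3,7,11-trien-1-yl]octahydronaphthalen-2(1H)-one, via dilithium alkoxide enolate 22 (not isolated)
Conditions: MeLi (2.2 equiv), THF, 0 °C; then MeI (1.2 equiv), −78 → 0 °C
Reagents that add atoms: iodomethane CI
Why: MeLi should cleave the silyl enol ether to the regiodefined C3–C4 lithium enolate (and deprotonate the hydroxyl), and C-methylation at C4 should complete the gem-dimethyl group with no new stereocentre (enolate regeneration from a silyl enol ether, then alkylation).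

Step 13
Reactants: 23 the 30-deoxy ketone
Product: 24 (4aS,5R,6R,8aS)-6-hydroxy-5-[(3E,7E,11E)-13-hydroxy-4,8,12-trimethyltrideca-3,7,11-trien-1-yl]-1,1,4a,6-tetramethyloctahydronaphthalen-2(1H)-one
Conditions: SeO2 (0.3 equiv), t-BuOOH, salicylic acid (10 mol %), CH2Cl2, 0 °C → rt
Reagents that add atoms: tert-butyl hydroperoxide CC(C)(C)OO; selenium dioxide O=[Se]=O
Why: SeO2-catalysed allylic oxidation with t-BuOOH should hydroxylate the (E)-methyl group of the terminal isopropylidene unit, the most accessible and most electron-rich alkene, by an ene reaction and 2,3-sigmatropic shift that keeps the E geometry.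

Step 14
Reactants: 24 the C30 alcohol
Product: 25 target
Conditions: Ac2O, pyridine, DMAP (5 mol %), CH2Cl2, 0 °C
Reagents that add atoms: acetic anhydride CC(=O)OC(C)=O
Why: Acetylation with Ac2O and pyridine should esterify the primary allylic alcohol only, the tertiary C8 hydroxyl being too hindered (nucleophilic acyl substitution).

**Compound list**

1 | (S)-γ-valerolactone [(5S)-5-methyloxolan-2-one] | C[C@@H]1OC(=O)CC1 | starting material
2 | (5S)-5-methyl-3-(phenylselanyl)oxolan-2-one (both C3 epimers) | C[C@@H]1OC(=O)C([Se]c2ccccc2)C1 | intermediate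
3 | (5S)-5-methylfuran-2(5H)-one | C[C@@H]1OC(=O)C=C1 | intermediate
4 | (2E,6E)-farnesyl bromide | CC(C)=CCC/C(C)=C/CC/C(C)=C/CBr | starting material
5 | isopropoxydimethyl[(3E,7E)-4,8,12-trimethyltrideca-3,7,11-trien-1-yl]silane | CC(C)=CCC/C(C)=C/CC/C(C)=C/CC[Si](C)(C)OC(C)C | intermediate
6 | (3E,7E)-homofarnesol | CC(C)=CCC/C(C)=C/CC/C(C)=C/CCO | intermediate
7 | (3E,7E)-homofarnesyl bromide | CC(C)=CCC/C(C)=C/CC/C(C)=C/CCBr | intermediate
8 | ethyl vinyl ketone (pent-1-en-3-one) | C=CC(=O)CC | starting material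
9 | 1-bromopentan-3-one | BrCCC(=O)CC | intermediate
10 | 2-(2-bromoethyl)-2-ethyl-1,3-dioxolane | CCC1(CCBr)OCCO1 | intermediate
11 | (3E,7E)-homofarnesylmagnesium bromide | CC(C)=CCC/C(C)=C/CC/C(C)=C/CC[Mg]Br | intermediate
12 | bromomagnesium enolate of (4R,5S)-5-methyl-4-homofarnesyloxolan-2-one | CC(C)=CCC/C(C)=C/CC/C(C)=C/CC[C@@H]1C=C(O[Mg]Br)O[C@H]1C | intermediate
13 | (3R,4R,5S)-3,5-dimethyl-4-[(3E,7E)-4,8,12-trimethyltrideca-3,7,11-trien-1-yl]oxolan-2-one | CC(C)=CCC/C(C)=C/CC/C(C)=C/CC[C@@H]1[C@@H](C)C(=O)O[C@H]1C | intermediate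
14 | lithium enolate of 13 | CC(C)=CCC/C(C)=C/CC/C(C)=C/CC[C@@H]1C(C)=C(O[Li])O[C@H]1C | intermediate
15 | (3R,4R,5S)-3-[2-(2-ethyl-1,3-dioxolan-2-yl)ethyl]-3,5-dimethyl-4-[(3E,7E)-4,8,12-trimethyltrideca-3,7,11-trien-1-yl]oxolan-2-one | CC(C)=CCC/C(C)=C/CC/C(C)=C/CC[C@@H]1[C@@](C)(CCC2(CC)OCCO2)C(=O)O[C@H]1C | intermediate
16 | (2R,3R,4S)-2-[2-(2-ethyl-1,3-dioxolan-2-yl)ethyl]-2-methyl-3-[(3E,7E)-4,8,12-trimethyltrideca-3,7,11-trien-1-yl]pentane-1,4-diol | CC(C)=CCC/C(C)=C/CC/C(C)=C/CC[C@@H]([C@H](C)O)[C@](C)(CO)CCC1(CC)OCCO1 | intermediate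
17 | (2R,3R,6E,10E)-3-acetyl-2-[2-(2-ethyl-1,3-dioxolan-2-yl)ethyl]-2,7,11,15-tetramethylhexadeca-6,10,14-trienal | CC(C)=CCC/C(C)=C/CC/C(C)=C/CC[C@@H](C(C)=O)[C@](C)(C=O)CCC1(CC)OCCO1 | intermediate
18 | (2R,3R,6E,10E)-3-acetyl-2,7,11,15-tetramethyl-2-(3-oxopentyl)hexadeca-6,10,14-trienal | CC(C)=CCC/C(C)=C/CC/C(C)=C/CC[C@@H](C(C)=O)[C@](C)(C=O)CCC(=O)CC | intermediate
19 | (4S)-2,4-dimethyl-4-[(3R,6E,10E)-7,11,15-trimethyl-2-oxohexadeca-6,10,14-trien-3-yl]cyclohex-2-en-1-one | CC(C)=CCC/C(C)=C/CC/C(C)=C/CC[C@@H](C(C)=O)[C@@]1(C)CCC(=O)C(C)=C1 | intermediate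
20 | 2-oxazirconacyclopentane (Cp2Zr bridging O8 and C6; C8 R) | CC(C)=CCC/C(C)=C/CC/C(C)=C/CC[C@@H]([C@@]2(C)CC[Zr](C3C=CC=C3)(C4C=CC=C4)O2)[C@@]1(C)CCC(=O)C(C)=C1 | intermediate
21 | (1R,2R,4aS,8aS)-2,5,8a-trimethyl-1-[(3E,7E)-4,8,12-trimethyltrideca-3,7,11-trien-1-yl]-6-(trimethylsilyloxy)-1,2,3,4,4a,7,8,8a-octahydronaphthalen-2-ol | CC(C)=CCC/C(C)=C/CC/C(C)=C/CC[C@@H]1[C@@]2(C)CCC(O[Si](C)(C)C)=C(C)[C@H]2CC[C@@]1(C)O | intermediate
22 | dilithium alkoxide enolate from 21 | CC(C)=CCC/C(C)=C/CC/C(C)=C/CC[C@@H]1[C@@]2(C)CCC(O[Li])=C(C)[C@H]2CC[C@@]1(C)O[Li] | intermediate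
23 | (4aS,5R,6R,8aS)-6-hydroxy-1,1,4a,6-tetramethyl-5-[(3E,7E)-4,8,12-trimethyltrideca-3,7,11-trien-1-yl]octahydronaphthalen-2(1H)-one | CC(C)=CCC/C(C)=C/CC/C(C)=C/CC[C@@H]1[C@@]2(C)CCC(=O)C(C)(C)[C@H]2CC[C@@]1(C)O | intermediate
24 | (4aS,5R,6R,8aS)-6-hydroxy-5-[(3E,7E,11E)-13-hydroxy-4,8,12-trimethyltrideca-3,7,11-trien-1-yl]-1,1,4a,6-tetramethyloctahydronaphthalen-2(1H)-one | OC/C(C)=C/CC/C(C)=C/CC/C(C)=C/CC[C@@H]1[C@@]2(C)CCC(=O)C(C)(C)[C@H]2CC[C@@]1(C)O | intermediate
25 | target | CC(=O)OC/C(C)=C/CC/C(C)=C/CC/C(C)=C/CC[C@@H]1[C@@]2(C)CCC(=O)C(C)(C)[C@H]2CC[C@@]1(C)O | target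

**Step count and risks**

Total steps: 14. Longest linear sequence: 12 steps (steps 2–4 and 6–14, from 4).

Steps most likely to fail:

1. Step 11 (proposed new method). The zirconium–ethene reagent may couple at the enone carbonyl or be consumed by enolisation of the ketones. The copper-mediated closure at the hindered C5 may also be slower than protonolysis of the C6–metal bond. Fallback with known reactions only, setting out from 19: CH2=CHMgBr with CeCl3 in THF at −78 °C should add to the C8 ketone in the same Felkin–Anh sense to give the tertiary allylic alcohol F1. 9-BBN in THF at 0 °C followed by I2 and NaOMe should turn the vinyl group into the primary iodide F2. Bu3SnH with AIBN in benzene at 80 °C should generate the C6 radical, which closes 6-exo-trig onto C5 of the enone from the tether face and gives the cis-fused 4-methyl ketone F3. Equilibrating methylation at C4 with KOtBu and MeI in t-BuOH/THF brings the route back at 23.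

2. Step 10. With the acetyl group and the enone in one molecule, enolisation toward C9 would erode its configuration, and closure from the acetyl methyl group (aldol or Michael) would divert material. Fallback, setting out from 15: Me3Al and MeONHMe·HCl in CH2Cl2 should open the lactone to the hydroxy N-methoxy-N-methylamide F4. TBSOTf and 2,6-lutidine should give the silyl ether F5, and iBu2AlH in THF at −78 °C the aldehyde F6. PPTS in wet acetone and then KOH in MeOH should close ring A to the enone silyl ether F7, with no ketone at C8 during the base treatment. HF·pyridine should free the hydroxy enone F8, which is oxidised at once with the periodinane DMP and NaHCO3, and the route is back at 19.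

3. Step 13. Oxidation may spread to the allylic positions of the two internal alkenes and run on to the aldehyde. Fallback, setting out from 23: NBS in THF/H2O at 0 °C should form the terminal bromohydrin F9, since the end alkene reacts first in aqueous medium. K2CO3 in MeOH should close it to the epoxide F10, and HIO4 in THF/H2O should cleave the epoxide to the aldehyde F11. Ph3P=C(CH3)CHO in toluene at 80 °C should give the (E)-enal F12. NaBH(OAc)3 in benzene should reduce the aldehyde and not the C3 ketone, and the route is back at 24.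

**Further compounds**

F1 | step 11 | tertiary allylic alcohol (vinyl adduct of 19; C8 R) | CC(C)=CCC/C(C)=C/CC/C(C)=C/CC[C@@H]([C@](C)(O)C=C)[C@@]1(C)CCC(=O)C(C)=C1
F2 | step 11 | primary iodide at C6 | CC(C)=CCC/C(C)=C/CC/C(C)=C/CC[C@@H]([C@](C)(O)CCI)[C@@]1(C)CCC(=O)C(C)=C1
F3 | step 11 | cis-fused 4-methyl ketone (C4 epimers) | CC(C)=CCC/C(C)=C/CC/C(C)=C/CC[C@@H]1[C@@]2(C)CCC(=O)C(C)[C@H]2CC[C@@]1(C)O
F4 | step 10 | hydroxy N-methoxy-N-methylamide | CC(C)=CCC/C(C)=C/CC/C(C)=C/CC[C@@H]([C@H](C)O)[C@](C)(C(=O)N(C)OC)CCC1(CC)OCCO1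
F5 | step 10 | tert-butyldimethylsilyl ether of F4 | CC(C)=CCC/C(C)=C/CC/C(C)=C/CC[C@@H]([C@H](C)O[Si](C)(C)C(C)(C)C)[C@](C)(C(=O)N(C)OC)CCC1(CC)OCCO1
F6 | step 10 | silyloxy aldehyde | CC(C)=CCC/C(C)=C/CC/C(C)=C/CC[C@@H]([C@H](C)O[Si](C)(C)C(C)(C)C)[C@](C)(C=O)CCC1(CC)OCCO1
F7 | step 10 | ring A enone silyl ether | CC(C)=CCC/C(C)=C/CC/C(C)=C/CC[C@@H]([C@H](C)O[Si](C)(C)C(C)(C)C)[C@@]1(C)CCC(=O)C(C)=C1
F8 | step 10 | hydroxy enone | CC(C)=CCC/C(C)=C/CC/C(C)=C/CC[C@@H]([C@H](C)O)[C@@]1(C)CCC(=O)C(C)=C1
F9 | step 13 | terminal bromohydrin | CC(C)(O)C(Br)CC/C(C)=C/CC/C(C)=C/CC[C@@H]1[C@@]2(C)CCC(=O)C(C)(C)[C@H]2CC[C@@]1(C)O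
F10 | step 13 | terminal epoxide | CC3(C)OC3CC/C(C)=C/CC/C(C)=C/CC[C@@H]1[C@@]2(C)CCC(=O)C(C)(C)[C@H]2CC[C@@]1(C)O
F11 | step 13 | chain-shortened aldehyde | O=CCC/C(C)=C/CC/C(C)=C/CC[C@@H]1[C@@]2(C)CCC(=O)C(C)(C)[C@H]2CC[C@@]1(C)O
F12 | step 13 | (E)-enal at C30 | O=C/C(C)=C/CC/C(C)=C/CC/C(C)=C/CC[C@@H]1[C@@]2(C)CCC(=O)C(C)(C)[C@H]2CC[C@@]1(C)O
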